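We read each flask at 50 min, and in the south-west run the other mono adduct already reads 7% at 10.0 min and still reads 7% at 50.0 min, while substrate reads 1% at the end.

| flask | substrate | partner | remark | time |
|---|---|---|---|---|
| west | 0.20 mM | 0.13 mM | run made earlier |  |
| south-west | 0.20 mM | 0.26 mM | run made earlier |  |
| south-east | 0.20 mM | 0.61 mM | run made earlier |  |
| violet | 0.20 mM | 0.100 mM |  | 50 min |
| teal | 0.20 mM | 0.240 mM |  | 50 min |
| ochre | 0.20 mM | 0.600 mM |  | 50 min |

| run | time / min | other mono adduct / % | single product / % | substrate / % |
|---|---|---|---|---|
| west | 4.00 | 7 | 35 | 8 |
| west | 12.0 | 5 | 30 | 1 |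
| west | 25.0 | 4 | 30 | 1 |
| west | 40.0 | 7 | 30 | 0 |
| west | 50.0 | 7 | 25 | 0 |
| south-west | 10.0 | 7 | 26 | 1 |
| south-west | 20.0 | 6 | 25 | 4 |
| south-west | 30.0 | 7 | 24 | 0 |
| south-west | 40.0 | 7 | 23 | 0 |
| south-west | 50.0 | 7 | 26 | 1 |
| south-east | 4.00 | 3 | 0 | 0 |
| south-east | 8.00 | 1 | 0 | 0 |
| south-east | 15.0 | 0 | 0 | 0 |
| south-east | 25.0 | 2 | 3 | 1 |
| south-east | 50.0 | 3 | 0 | 2 |

(scatter of a reading: 1.5 percentage points)

- reactions considered so far: partner + other mono adduct -> bis adduct + by-product; partner + single product -> bis adduct + by-product; substrate + partner -> other mono adduct + by-product; partner -> decomposed reagent; substrate + partner -> single product + by-product; single product <-> isomer of the product; substrate + by-product -> side product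

- final other mono adduct, as a percentage of the substrate charged, for each flask in turn (violet, teal, ochre)

So we ask where one substrate molecule ends up. Its first meeting with partner makes a mono adduct, and a second meeting carries that mono adduct on to bis adduct. Each step costs one partner, so we count the partner ratio, the partner charged per substrate charged, written here for ochre as 3.00. Bis adduct needs two partners per substrate, so at a ratio below two partner is the limiting reagent for bis adduct.

The south-east run, at 3.05, lies above two and its last reading of other mono adduct is 3%, whereas south-west, at 1.30, lies below two and its last reading is 7%. Our own reckoning follows these neighbours, and it gives an order, not figures. Ochre stands beside south-east, and teal, at 1.20, stands beside south-west. Violet, at 0.500, has partner for fewer than one mono adduct per substrate, so we expect it to read lower than teal.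

The forecast gives 5.5% for violet, 7% for teal and 1% for ochre, and of the high charge it says “excess partner carries both mono adducts on to bis adduct quickly”.

The flasks give 4.16% in violet, 7.07% in teal and 0.719% in ochre, each within the margin of the forecast.

    partner + other mono adduct → bis adduct + by-product (k = 27.1 /M/s)
    partner + single product → bis adduct + by-product (k = 180 /M/s)
    substrate + partner → other mono adduct + by-product (k = 47.9 /M/s)
    partner → decomposed reagent (k = 0.00228 /s)
    substrate + partner → single product + by-product (k = 449 /M/s)
    single product ⇌ isomer of the product (K = 0.470, k = 8.30 × 10⁻⁴ /s)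
    substrate + by-product → side product (k = 79.6 /M/s)

In ochre at 50.0 min bis adduct stands at 94.7% of the substrate charged, which took 1.89 partners per substrate, and the decomposed reagent took 1.10 more, together 2.99 of the ratio of 3.00. In teal, with a ratio of 1.20, bis adduct, single product, its isomer and other mono adduct took 1.14 partners per substrate and the decomposed reagent 0.0555, with bis adduct at 33.7%.

The runs stem from a simulated flask with made-up constants.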